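The route rests on cutting the bond between the ketone carbon and the neighbouring CH2 of the three-carbon bridge. The acyl carbon sits on C6 of the 5,7-dihydroxychroman ring, flanked by the C5 and C7 hydroxyls. This salicyl-type arrangement lets rhodium insert into the formyl C–H bond of the corresponding aldehyde and hold the acyl hydride as a phenoxide chelate. Anti-Markovnikov hydroacylation of 6-ethenyl-2,2-dimethylchroman then forms the bond and should deliver the unprotected target in one atom-economical operation. The precursors are 5,7-dihydroxy-2,2-dimethylchroman-6-carbaldehyde (two steps from 4-hydroxy-2,6-dimethoxybenzaldehyde, whose single free hydroxyl fixes the position of the ring oxygen) and the vinylchroman (two steps from 4-bromophenol).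

Key step: step 5

Step 1
Reactants: 1 4-bromophenol; 2 isoprene
Product: 4 6-bromo-2,2-dimethylchroman, via 4-bromo-2-prenylphenol 3 (not isolated)
Conditions: 2 (2 equiv), Amberlyst 15, heptane/THF, 70 °C, sealed vessel
Reagents that add atoms: none
Why: Acid-catalysed Friedel–Crafts ortho-prenylation by the allyl cation from isoprene, then Markovnikov hydroalkoxylation of the prenyl double bond by the phenol (formal [3+3] chroman annulation); bromine blocks the para position, so C-alkylation can only occur ortho to the hydroxyl.

Step 2
Reactants: 4 6-bromo-2,2-dimethylchroman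
Product: 5 6-ethenyl-2,2-dimethylchroman
Conditions: potassium vinyltrifluoroborate, PdCl2(dppf) (cat.), K2CO3, dioxane/H2O, 90 °C
Reagents that add atoms: potassium vinyltrifluoroborate, C=C[B-](F)(F)F.[K+]
Why: Suzuki–Miyaura cross-coupling of an aryl bromide with a vinyltrifluoroborate; the cyclic ether is inert to Pd(0) and carbonate.

Step 3
Reactants: 6 4-hydroxy-2,6-dimethoxybenzaldehyde; 2 isoprene
Product: 8 5,7-dimethoxy-2,2-dimethylchroman-6-carbaldehyde, via C3-prenyl phenol 7 (not isolated)
Conditions: 2 (1.5 equiv, added in portions), Amberlyst 15, heptane/THF, 70 °C, sealed vessel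
Reagents that add atoms: none
Why: The same Friedel–Crafts prenylation/hydroalkoxylation annulation; C3 and C5 are equivalent, activated by three oxygens and only meta to the formyl group, and the single free hydroxyl is para to CHO, so the ring oxygen can only end up para to the formyl carbon, while the vinylogous-ester aldehyde is too deactivated for Prins chemistry.

Step 4
Reactants: 8 5,7-dimethoxy-2,2-dimethylchroman-6-carbaldehyde
Product: 9 5,7-dihydroxy-2,2-dimethylchroman-6-carbaldehyde
Conditions: AlCl3 (3.5 equiv), CH2Cl2, 0 °C to rt; then ice/2 M HCl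
Reagents that add atoms: none
Why: Lewis-acid demethylation of aryl methyl ethers ortho to a carbonyl group (aluminium bound to C=O and the ortho oxygen, chloride removing methyl as chloromethane), a reaction type established for 2,6-dimethoxybenzaldehydes; the cyclic tertiary ether para to the formyl group is not chelated and should be spared.

Step 5
Reactants: 9 5,7-dihydroxy-2,2-dimethylchroman-6-carbaldehyde; 5 6-ethenyl-2,2-dimethylchroman (1.5 equiv)
Product: 10 1-(5,7-dihydroxy-2,2-dimethylchroman-6-yl)-3-(2,2-dimethylchroman-6-yl)propan-1-one
Conditions: [Rh(cod)OMe]2 (2.5 mol%), bulky BINOL-derived phosphoramidite (10 mol%, racemic is sufficient), K3PO4 (10 mol%), THF, 70 °C, argon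
Reagents that add atoms: none
Why: The base and Rh–OMe convert one of the two hydroxyls flanking the formyl group of 9 into a rhodium phenoxide, Rh(I) inserts into the adjacent formyl C–H bond to give a five-membered O,C-chelated acyl rhodium(III) hydride that is held against decarbonylation, the vinyl group of 5 coordinates and inserts reversibly into Rh–H, and C–C reductive elimination from the primary alkyl joins the carbonyl carbon to the terminal CH2. The closest known reaction type is the chelation-assisted rhodium-catalysed anti-Markovnikov intermolecular hydroacylation of terminal alkenes with salicylaldehydes. No ring is closed and no stereocentre is formed. The step needs linear over branched selectivity and C–C bond formation over decarbonylation: the aroyl ligand is substituted at both ortho positions (chelating oxygen and second hydroxyl), which together with the bulky phosphoramidite should make reductive elimination at the secondary benzylic carbon much slower than at the primary carbon, while reversible hydride insertion funnels both rhodium alkyls to the linear ketone. Because both hydroxyls are ortho to the formyl group, chelation is available whichever one is deprotonated, and no protecting group is needed.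

Compound list
1 | 4-bromophenol | Oc1ccc(Br)cc1 | starting material
2 | isoprene (2-methylbuta-1,3-diene) | C=CC(C)=C | starting material
3 | 4-bromo-2-(3-methylbut-2-en-1-yl)phenol | CC(C)=CCc1cc(Br)ccc1O | intermediate
4 | 6-bromo-2,2-dimethylchroman | CC1(C)CCc2cc(Br)ccc2O1 | intermediate
5 | 6-ethenyl-2,2-dimethylchroman | CC1(C)CCc2cc(C=C)ccc2O1 | intermediate
6 | 4-hydroxy-2,6-dimethoxybenzaldehyde | COc1cc(O)cc(OC)c1C=O | starting material
7 | 4-hydroxy-2,6-dimethoxy-3-(3-methylbut-2-en-1-yl)benzaldehyde | COc1cc(O)c(CC=C(C)C)c(OC)c1C=O | intermediate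
8 | 5,7-dimethoxy-2,2-dimethylchroman-6-carbaldehyde | COc1cc2OC(C)(C)CCc2c(OC)c1C=O | intermediate
9 | 5,7-dihydroxy-2,2-dimethylchroman-6-carbaldehyde | O=Cc1c(O)cc2OC(C)(C)CCc2c1O | intermediate
10 | 1-(5,7-dihydroxy-2,2-dimethylchroman-6-yl)-3-(2,2-dimethylchroman-6-yl)propan-1-one (no stereocentre) | CC1(C)CCc2cc(CCC(=O)c3c(O)cc4c(c3O)CCC(C)(C)O4)ccc2O1 | target

Total step count: 5. Longest linear sequence: 3 steps (6 to 8 to 9 to 10, or 1 to 4 to 5 to 10).

Steps most likely to fail

Step 5. Reductive elimination at the benzylic carbon could compete and give the branched ketone, or the acyl rhodium hydride could decarbonylate and poison the catalyst. The fallback forms the same bond by polar chemistry, sets out from 5 and 9 and returns at 10. Hydroboration–oxidation of 5 (9-BBN, THF; then NaOH/H2O2) should give 2-(2,2-dimethylchroman-6-yl)ethanol F1, and Appel iodination (I2, PPh3, imidazole, CH2Cl2) should give 6-(2-iodoethyl)-2,2-dimethylchroman F2. Aldehyde 9 is protected with MOMCl/NaH in DMF as 5,7-bis(methoxymethoxy)-2,2-dimethylchroman-6-carbaldehyde F3. Iodine–lithium exchange on F2 (t-BuLi, Et2O, −78 °C) and addition to F3 should give the racemic carbinol 1-[5,7-bis(methoxymethoxy)-2,2-dimethylchroman-6-yl]-3-(2,2-dimethylchroman-6-yl)propan-1-ol F4. Dess–Martin oxidation should give the bis-MOM ketone 1-[5,7-bis(methoxymethoxy)-2,2-dimethylchroman-6-yl]-3-(2,2-dimethylchroman-6-yl)propan-1-one F5, and HCl in MeOH at 40 °C should release 10.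

Step 3. C-alkylation of the formyl-deactivated phenol could be slow relative to isoprene oligomerisation, or a second prenylation could occur at C8 of the product. The fallback builds the pyran ring from the oxygen outward, sets out from 6 and returns at 8. O-Alkylation of 6 with 3-chloro-3-methylbut-1-yne (DBU, CuCl2 cat., MeCN, 0 °C) should give 2,6-dimethoxy-4-[(2-methylbut-3-yn-2-yl)oxy]benzaldehyde F6. Thermal propargyl Claisen rearrangement with hydrogen shift and 6π-oxa-electrocyclisation (N,N-diethylaniline, 150 °C) should give 5,7-dimethoxy-2,2-dimethyl-2H-chromene-6-carbaldehyde F7, since both ortho positions are equivalent. Hydrogenation of the C3=C4 bond (H2, Pd/C, EtOAc, rt) should give 8.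

Step 4. Cleavage of the second methyl ether could stall after the first aluminium chelate has formed, or Lewis-acid ionisation of the chroman C2–O1 bond could allow the pyran ring to re-close on a neighbouring oxygen. The fallback avoids methyl ethers and Lewis acid, sets out from isoprene 2 and returns at 9. Annulation of phloroglucinol F8 with 2 (Amberlyst 15, THF, 65 °C) should give 5,7-dihydroxy-2,2-dimethylchroman F9, the only possible constitutional isomer. MOMCl/i-Pr2NEt in CH2Cl2 should give 5,7-bis(methoxymethoxy)-2,2-dimethylchroman F10. Directed ortho-lithiation at C6, between the two MOM ethers (n-BuLi, TMEDA, THF, 0 °C), with DMF quench should give the aldehyde 5,7-bis(methoxymethoxy)-2,2-dimethylchroman-6-carbaldehyde F3, and HCl in MeOH should give 9.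

Further compounds
F1 | step 5 | 2-(2,2-dimethylchroman-6-yl)ethanol | CC1(C)CCc2cc(CCO)ccc2O1
F2 | step 5 | 6-(2-iodoethyl)-2,2-dimethylchroman | CC1(C)CCc2cc(CCI)ccc2O1
F3 | step 5 | 5,7-bis(methoxymethoxy)-2,2-dimethylchroman-6-carbaldehyde | COCOc1cc2OC(C)(C)CCc2c(OCOC)c1C=O
F4 | step 5 | rac-1-[5,7-bis(methoxymethoxy)-2,2-dimethylchroman-6-yl]-3-(2,2-dimethylchroman-6-yl)propan-1-ol | COCOc1cc2OC(C)(C)CCc2c(OCOC)c1C(O)CCc1ccc2OC(C)(C)CCc2c1
F5 | step 5 | 1-[5,7-bis(methoxymethoxy)-2,2-dimethylchroman-6-yl]-3-(2,2-dimethylchroman-6-yl)propan-1-one | COCOc1cc2OC(C)(C)CCc2c(OCOC)c1C(=O)CCc1ccc2OC(C)(C)CCc2c1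
F6 | step 3 | 2,6-dimethoxy-4-[(2-methylbut-3-yn-2-yl)oxy]benzaldehyde | COc1cc(OC(C)(C)C#C)cc(OC)c1C=O
F7 | step 3 | 5,7-dimethoxy-2,2-dimethyl-2H-chromene-6-carbaldehyde | COc1cc2OC(C)(C)C=Cc2c(OC)c1C=O
F8 | step 4 | phloroglucinol (commercial) | Oc1cc(O)cc(O)c1
F9 | step 4 | 5,7-dihydroxy-2,2-dimethylchroman | CC1(C)CCc2c(O)cc(O)cc2O1
F10 | step 4 | 5,7-bis(methoxymethoxy)-2,2-dimethylchroman | COCOc1cc(OCOC)c2CCC(C)(C)Oc2c1
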